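Numbering used throughout: C1 is the fully substituted ring carbon bearing the tertiary hydroxyl and C7 (the CH2OBz carbon); C2 is CH–OBz, C3=C4 the ring alkene, C5 CH–OBz and C6 CH–OH.

## Analysis of the target

The target 18 is a monocyclic cyclohex-3-ene in which all four sp3 ring carbons are oxygenated stereocentres, (1S,2R,5R,6S), with benzoates on the C2, C5 and C7 oxygens and free hydroxyls on C1 and C6. The oxygens on C1, C2 and C6 lie on one ring face and the C5 benzoate on the other, so the tertiary hydroxyl is cis to both neighbours, C5/C6 are trans, and the two allylic benzoates are trans across the ring. The sensitive points are the benzoates next to free hydroxyls (acyl migration under base, above all C5 to C6), the allylic C–O bonds, and the readiness of any intermediate with a carbonyl or a leaving group on this ring to eliminate towards an arene. The synthesis is hard for two reasons: five chemically similar oxygens must be told apart, and the quaternary C1 must carry its hydroxyl on the more crowded face. The strategy rests on one observation: the oxygens on C2, C5 and C6 have the all-trans arrangement of conduritol B (6), with the benzoates exactly on its two allylic carbons. A conduritol B 2,5-dibenzoate is C2-symmetric, so its two remaining hydroxyls (C1 and C6) are homotopic. Oxidising either gives the same C1 ketone, on which C7 and the cis tertiary hydroxyl can then be built.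

## Retrosynthetic reasoning

**C7–O bond (18 to 17 + 9).** The primary benzoate is cut first, back to spiro-epoxy alcohol 17 and benzoic acid 9. Opening at the unhindered CH2 touches no stereocentre, places the third benzoate regiospecifically and releases the tertiary hydroxyl in the same event. The forward reaction must attack C7 only and must not let a benzoate migrate.

**Epoxide oxygen at C1 (17 to 16).** The C1–O bond is traced to the exocyclic alkene of allylic alcohol 16. The C6 hydroxyl sits on the face that the C1 oxygen must occupy, so a hydroxyl-directed epoxidation can set the quaternary centre. The forward reaction has to prefer the exocyclic alkene over the ring alkene and the hydroxyl face over the open face.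

**C1=C7 bond (16 to 15 to 14).** The only C–C bond of the route is cut at the one carbon where the target departs from the conduritol pattern, giving ketone 14. The C6 oxygen is kept as a silyl ether (15) until the alkene is in place. The forward methylenation must be non-basic, because 14 carries a β-benzoate and an allylic α-hydrogen.

**C1 oxidation level and differentiation (14 to 13 to 12).** Ketone 14 comes from monosilyl ether 13, and 13 from the C2-symmetric diol 12. Because the two hydroxyls of 12 are homotopic, it does not matter which one is silylated; this removes any selectivity problem between C1 and C6.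

**Carbonates (12 to 11).** The diol is unmasked from bis-carbonate 11 under reducing, non-basic conditions that leave allylic benzoates alone.

**C2–O and C5–O bonds (11 to 8 + 9).** The two allylic benzoate C–O bonds are cut together, back to racemic tetracarbonate 8 and two equivalents of 9. These are the only C–O bonds on the ring that a palladium catalyst can make and break, and they coincide with the benzoate positions of 18. A chiral palladium–diphosphine catalyst can therefore install both benzoates and the absolute configuration at once, using both enantiomers of the racemate. The forward reaction must ionise only allylic carbonates, re-form the C–O bonds with net retention and favour 1,4- over 1,2-disubstitution.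

**Racemic precursor (8 to 6 + 7; 6 to 5 to 3 to 2 to 1).** Tetracarbonate 8 is the peracylation product of (±)-conduritol B (6) with four equivalents of chloroformate 7, one per hydroxyl. Tetrol 6 comes from tetraacetate 5, and 5 from the all-trans dibromodiol 3 by acetylation (diacetate 4) and substitution with neighbouring-group participation. Diol 3 is the reduction product of dibromodione 2, the bromine adduct of p-benzoquinone 1. This part is short, scalable and makes no demand on enantiocontrol.

## Alternatives that were turned down

**Alternative 1: enzymatic ipso,ortho-dihydroxylation of an arene.** The disconnection removes the C1–O and C2–O bonds and reaches benzoic acid (9). In the forward key step, whole cells with a benzoate dioxygenase and no diol dehydrogenase add two cis hydroxyls to the ipso and ortho carbons of 9. The product is the diene acid A1, (1S,2R)-1,2-dihydroxycyclohexa-3,5-diene-1-carboxylic acid.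
- For it: one step from 9 delivers the quaternary C1 with its carbon substituent (the future C7), the cis C1/C2 diol and the correct absolute configuration. The whole route would be clearly shorter than the one chosen.
- Against it: A1 is a fermentation product of a blocked mutant strain, not a catalogue chemical, and it dehydrates to an arene with traces of acid.
- The remaining work is not trivial. The C5 and C6 oxygens must be added trans across one double bond of a conjugated diene, with C6–O cis to C1–O. That means face- and site-selective monoepoxidation where both double bonds are allylic to a directing hydroxyl, followed by benzoate opening at C5 in competition with SN2′ attack at C3.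
- Three benzoates must then be placed on three of five hydroxyls, with the two secondary ones (C2, C6) to be distinguished.
- Comparison: Alternative 1 is stronger on step economy and on the quaternary centre. The chosen route offers instead purely chemical, purchasable inputs, either enantiomer by choice of ligand, and C2/C5 benzoates placed regiospecifically in the step that sets the absolute configuration.

**Alternative 2: boron-tethered oxa-Michael desymmetrisation of a p-quinol.** The disconnection cuts the C6–O bond back to the achiral dienone A2, 4-(benzoyloxymethyl)-4-hydroxycyclohexa-2,5-dien-1-one. In the forward key step the tertiary hydroxyl of A2 forms a hemiester with phenylboronic acid A4. Under a chiral amine–thiourea its B–OH oxygen adds to one of the two enantiotopic enone arms, giving the cis-fused boronate A3.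
- For it: A2 is a few steps from a simple phenol, C7 and its benzoate are present from the start, and one organocatalytic step sets C1 and C6 with the required cis relationship.
- Against it: A3 has a ketone at C4, a methylene at C5 and an alkene at C2=C3, so none of the other ring positions is at the oxidation pattern of 18.
- Reaching 18 needs an α-oxygenation at C5 trans to C6–O and a 1,3-transposition of the enone (C4=O/C2=C3 to C2–O/C3=C4) with the C2 oxygen cis to C1–O. The usual epoxidation/Wharton-type sequences use basic and nucleophilic reagents that cleave benzoates and drive β-oxygenated cyclohexenones to phenols.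
- The enantioselectivity of the desymmetrisation with this particular C1 substituent is untested.
- Comparison: Alternative 2 is stronger in having the quaternary centre from the first step. The chosen route offers instead all three secondary oxygens in the correct relative configuration from the start and only one redox manipulation of the ring.

**Alternative 3: Ireland–Claisen ring contraction of a sugar lactone.** The disconnection cuts the C1–C2 bond and re-forms a lactone C4–O bond. In the forward key step the silyl ketene acetal of a protected hexonolactone, carrying a (Z)-silyloxyvinyl group on the carbon bound to the ring oxygen, rearranges through a boat transition state. The product is the cyclohexene acid A5, with a C1,C6-acetonide, silyl ethers at C2 and C5, and the carboxyl (future C7) on C1.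
- For it: the absolute configuration comes from the chiral pool, and one pericyclic step forms the carbocycle, the quaternary centre and the C2 stereocentre by suprafacial chirality transfer.
- Against it: the substrate needs many steps, including a geometrically pure (Z)-enol ether on which the C2 configuration depends. The outcome also hinges on a clean boat over chair preference for two centres at once.
- After the key step the acid must be reduced, two silyl ethers exchanged for benzoates, the acetonide removed beside allylic benzoates and the primary hydroxyl benzoylated selectively, so the sequence is long and heavy in protecting-group steps.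
- Comparison: Alternative 3 is stronger in needing no enantioselective catalysis and in forging the quaternary C–C bond directly. The chosen route offers instead a much shorter sequence in which the benzoates are introduced by the key step itself rather than by later exchange.

Key step: step 6

Assumption: the (R,R) enantiomer of the diphosphine is taken to steer benzoate to the allyl terminus that leads to the (2R,5R) series; the sense depends only on the hand of the ligand, and the (S,S) ligand would be used in the same way if a trial on 8 shows the opposite sense.

## Route

Step 1
Reactants: 1 p-benzoquinone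
Product: 2 (±)-trans-5,6-dibromocyclohex-2-ene-1,4-dione
Conditions: Br2 (1.0 equiv), CHCl3, 0 °C
Reagents that add atoms: bromine, BrBr
Why: Electrophilic addition of one equivalent of bromine to one C=C of the quinone runs through a bromonium ion with anti opening, so the two bromines end up trans (racemate); the adduct is less electron-rich than 1 and should not add a second equivalent at 0 °C.

Step 2
Reactants: 2 (±)-trans-5,6-dibromocyclohex-2-ene-1,4-dione
Product: 3 (±)-(1R*,2S*,3S*,4R*)-2,3-dibromocyclohex-5-ene-1,4-diol (all-trans)
Conditions: NaBH4, Et2O–H2O, −5 → 0 °C
Reagents that add atoms: none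
Why: Borohydride 1,2-reduction of both carbonyls; hydride is expected to enter each carbonyl from the face that leaves the new hydroxyl trans to its neighbouring bromine, the established course for this dione, giving the all-trans dibromodiol, and the low temperature suppresses conjugate reduction and loss of HBr.

Step 3
Reactants: 3 (±)-all-trans-2,3-dibromocyclohex-5-ene-1,4-diol
Product: 5 (±)-conduritol B tetraacetate (all-trans cyclohex-5-ene-1,2,3,4-tetrayl tetraacetate), via dibromide diacetate 4 (not isolated)
Conditions: Ac2O, AcOH, KOAc, reflux
Reagents that add atoms: acetic anhydride, CC(=O)OC(C)=O; potassium acetate, CC(=O)[O-].[K+]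
Why: Acetylation to 4 is followed by substitution with neighbouring-group participation: each acetoxy group, trans to the adjacent bromine, displaces it to a bridged acetoxonium ion that acetate reopens trans, so both C–Br carbons are substituted with net retention and the all-trans tetraacetate should be isolable by crystallisation from minor diastereomers.

Step 4
Reactants: 5 (±)-conduritol B tetraacetate
Product: 6 (±)-conduritol B [(1R*,2S*,3S*,4R*)-cyclohex-5-ene-1,2,3,4-tetrol]
Conditions: NaOMe (cat.), MeOH, rt
Reagents that add atoms: none
Why: Zemplén transesterification with catalytic methoxide removes the four acetates as methyl acetate without touching any stereocentre.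

Step 5
Reactants: 6 (±)-conduritol B; 7 2,2,2-trichloroethyl chloroformate (5 equiv)
Product: 8 (±)-conduritol B tetrakis(2,2,2-trichloroethyl carbonate)
Conditions: 7 (5 equiv), pyridine, DMAP (cat.), CH2Cl2, 0 °C → rt
Reagents that add atoms: 2,2,2-trichloroethyl chloroformate (three further equivalents of 7), ClC(=O)OCC(Cl)(Cl)Cl.ClC(=O)OCC(Cl)(Cl)Cl.ClC(=O)OCC(Cl)(Cl)Cl
Why: Acylation of all four secondary hydroxyls with a chloroformate under nucleophilic catalysis takes up four of the five equivalents of 7, one per hydroxyl, each with loss of HCl to pyridine; the excess at low temperature should outpace cyclic-carbonate formation between neighbouring oxygens, and this carbonate is chosen because it ionises on palladium far more readily than an acetate and is later removable by zinc beside benzoates.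

Step 6
Reactants: 8 (±)-conduritol B tetrakis(2,2,2-trichloroethyl carbonate); 9 benzoic acid (2.5 equiv)
Product: 11 (1R,4R,5S,6S)-5,6-bis[(2,2,2-trichloroethoxy)carbonyloxy]cyclohex-2-ene-1,4-diyl dibenzoate, via monobenzoate tricarbonate 10 (not isolated)
Conditions: Pd2(dba)3·CHCl3 (2.5 mol %), (1R,2R)-N,N'-bis[2-(diphenylphosphanyl)benzoyl]cyclohexane-1,2-diamine (7.5 mol %), NaOH (2.2 equiv), (n-Hex)4NBr, CH2Cl2–H2O, rt
Reagents that add atoms: none
Why: Zerovalent palladium ionises an allylic trichloroethyl carbonate of either enantiomer of 8 anti to the leaving group, the carbonate anion loses CO2 so ionisation cannot reverse, and both enantiomers give the same meso η3-allyl complex (mirror plane through the central allyl carbon and the ring carbon opposite). The chiral diphosphine then directs benzoate, arriving anti to palladium, to one of the two enantiotopic allyl termini, which sets C2 under ligand control and, ionisation and attack both being inversions, keeps the new C–O bond trans to its neighbour (10). The second allylic carbonate of 10 ionises and is attacked at the terminus the ligand again prefers, which sets C5 and gives the C2-symmetric 11; the antipode of 10 would be steered by the same preference to an unsymmetrical 1,2-dibenzoate rather than to the enantiomer of 11, so the second substitution proof-reads the first and the enantiomeric purity of 11 should exceed the selectivity of a single attack. The closest known reaction type is the Tsuji–Trost dynamic kinetic asymmetric substitution of racemic conduritol B tetraesters with carboxylates. No ring is closed; two C–O bonds are formed. Of the four stereocentres of 11, C2 and C5 are fixed by the ligand and C1 and C6 by the all-trans relative configuration carried over from 8 through double inversion. The step needs chemoselectivity for allylic over non-allylic carbonates (only allylic C–O bonds ionise), 1,4- over 1,2-disubstitution (same terminus preference in both rounds) and full turnover of the slower enantiomer, which the high leaving-group ability of the trichloroethyl carbonate should secure where acetates would merely be resolved. Benzoate is kept in excess over base so that hydroxide and trichloroethoxide do not compete as nucleophiles.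

Step 7
Reactants: 11 dibenzoate bis(trichloroethyl carbonate)
Product: 12 (1R,4R,5R,6R)-5,6-dihydroxycyclohex-2-ene-1,4-diyl dibenzoate (C2-symmetric trans-diol)
Conditions: Zn dust, AcOH–THF, rt
Reagents that add atoms: none
Why: Reductive β-elimination: zinc inserts into a C–Cl bond of each trichloroethyl group, which fragments to 1,1-dichloroethene, CO2 and the alkoxide, protonated by acetic acid; the acidic medium disfavours benzoate migration to the freed hydroxyls, and allylic benzoates and the alkene are inert to zinc.

Step 8
Reactants: 12 C2-symmetric diol dibenzoate
Product: 13 (1R,4R,5R,6S)-5-(tert-butyldimethylsilyloxy)-6-hydroxycyclohex-2-ene-1,4-diyl dibenzoate (silyl ether on the C6 oxygen, free hydroxyl on C1)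
Conditions: TBSOTf (1.0 equiv), 2,6-lutidine, CH2Cl2, −78 °C
Reagents that add atoms: tert-butyldimethylsilyl trifluoromethanesulfonate, CC(C)(C)[Si](C)(C)OS(=O)(=O)C(F)(F)F
Why: Silylation of either homotopic hydroxyl of the C2-symmetric diol gives the same monosilyl ether; the bulky group slows silylation of the neighbouring hydroxyl, unreacted 12 and any bis-silyl ether can be recycled, and the low temperature with a hindered non-nucleophilic base avoids acyl migration.

Step 9
Reactants: 13 monosilyl ether
Product: 14 (1R,4R,5S)-5-(tert-butyldimethylsilyloxy)-6-oxocyclohex-2-ene-1,4-diyl dibenzoate (C1 ketone)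
Conditions: Dess–Martin periodinane, CH2Cl2, 0 °C → rt; filtration through silica, used at once
Reagents that add atoms: none
Why: Dess–Martin oxidation of the remaining secondary alcohol under neutral to weakly acidic conditions; base is excluded because 14 has a β-benzoate (C5) and an allylic α-hydrogen (C2) and would eliminate and aromatise.

Step 10
Reactants: 14 C1 ketone
Product: 15 (1R,4R,5R)-5-(tert-butyldimethylsilyloxy)-6-methylidenecyclohex-2-ene-1,4-diyl dibenzoate
Conditions: Zn, CH2Br2, TiCl4 (reagent pre-formed in THF), CH2Cl2, 0 °C → rt
Reagents that add atoms: dibromomethane, BrCBr
Why: Takai–Lombardo methylenation: the gem-dimetallic methylene reagent is non-basic and selective for ketones over esters, so the enolisable, elimination-prone ketone should be converted to the exocyclic alkene without loss of benzoate or silyl ether; no stereocentre is formed.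

Step 11
Reactants: 15 silyl-protected exocyclic alkene
Product: 16 (1R,4R,5R)-5-hydroxy-6-methylidenecyclohex-2-ene-1,4-diyl dibenzoate (allylic alcohol)
Conditions: HF·pyridine, pyridine, THF, 0 °C → rt
Reagents that add atoms: none
Why: Fluoride-driven cleavage of the silyl ether in a buffered acidic medium; unlike basic fluoride sources this should not move the C5 benzoate onto the liberated C6 hydroxyl.

Step 12
Reactants: 16 allylic alcohol
Product: 17 (3S,4R,7R,8S)-8-hydroxy-1-oxaspiro[2.5]oct-5-ene-4,7-diyl dibenzoate (spiro-epoxide, epoxide oxygen cis to the C6 hydroxyl)
Conditions: VO(acac)2 (cat.), t-BuOOH, CH2Cl2, 0 °C → rt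
Reagents that add atoms: tert-butyl hydroperoxide, CC(C)(C)OO
Why: Hydroxyl-directed epoxidation: the C6 hydroxyl binds vanadium as an alkoxide and the coordinated alkyl peroxide delivers oxygen to the adjacent exocyclic alkene on the hydroxyl face, which sets C1 with its oxygen cis to C6–OH and to C2–OBz; the ring alkene is only homoallylic to the hydroxyl and is deactivated by two allylic benzoates.

Step 13
Reactants: 17 spiro-epoxy alcohol; 9 benzoic acid (2 equiv)
Product: 18 [(1S,2R,5R,6S)-2,5-bis(benzoyloxy)-1,6-dihydroxycyclohex-3-en-1-yl]methyl benzoate (target)
Conditions: Ti(OiPr)4 (1.5 equiv), CH2Cl2, rt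
Reagents that add atoms: none
Why: Titanium-mediated opening of a 2,3-epoxy alcohol by a carboxylic acid: the C6 alkoxide and the epoxide oxygen chelate titanium, which activates the epoxide and sends benzoate to the distal carbon, here the unhindered primary C7; the C1–O bond is not broken, so C1 keeps its configuration.

## Compound list

1 | p-benzoquinone | O=C1C=CC(=O)C=C1 | starting material
2 | (±)-trans-5,6-dibromocyclohex-2-ene-1,4-dione (racemate, one enantiomer drawn) | O=C1C=CC(=O)[C@H](Br)[C@H]1Br | intermediate
3 | (±)-(1R*,2S*,3S*,4R*)-2,3-dibromocyclohex-5-ene-1,4-diol (racemate, one enantiomer drawn) | Br[C@H]1[C@H](O)C=C[C@@H](O)[C@@H]1Br | intermediate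
4 | (±)-(1R*,2S*,3S*,4R*)-2,3-dibromocyclohex-5-ene-1,4-diyl diacetate (not isolated; racemate, one enantiomer drawn) | Br[C@H]1[C@H](OC(C)=O)C=C[C@@H](OC(C)=O)[C@@H]1Br | intermediate
5 | (±)-conduritol B tetraacetate (racemate, one enantiomer drawn) | CC(=O)O[C@H]1[C@H](OC(C)=O)C=C[C@@H](OC(C)=O)[C@@H]1OC(C)=O | intermediate
6 | (±)-conduritol B (racemate, one enantiomer drawn) | O[C@H]1[C@H](O)C=C[C@@H](O)[C@@H]1O | intermediate
7 | 2,2,2-trichloroethyl chloroformate | ClC(=O)OCC(Cl)(Cl)Cl | starting material
8 | (±)-conduritol B tetrakis(2,2,2-trichloroethyl carbonate) (racemate, one enantiomer drawn) | ClC(Cl)(Cl)COC(=O)O[C@H]1[C@H](OC(=O)OCC(Cl)(Cl)Cl)C=C[C@@H](OC(=O)OCC(Cl)(Cl)Cl)[C@@H]1OC(=O)OCC(Cl)(Cl)Cl | intermediate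
9 | benzoic acid | OC(=O)c1ccccc1 | starting material
10 | (1R,4R,5S,6S)-4,5,6-tris[(2,2,2-trichloroethoxy)carbonyloxy]cyclohex-2-en-1-yl benzoate (not isolated) | ClC(Cl)(Cl)COC(=O)O[C@H]1[C@H](OC(=O)c2ccccc2)C=C[C@@H](OC(=O)OCC(Cl)(Cl)Cl)[C@@H]1OC(=O)OCC(Cl)(Cl)Cl | intermediate
11 | (1R,4R,5S,6S)-5,6-bis[(2,2,2-trichloroethoxy)carbonyloxy]cyclohex-2-ene-1,4-diyl dibenzoate | ClC(Cl)(Cl)COC(=O)O[C@H]1[C@H](OC(=O)c2ccccc2)C=C[C@@H](OC(=O)c2ccccc2)[C@@H]1OC(=O)OCC(Cl)(Cl)Cl | intermediate
12 | (1R,4R,5R,6R)-5,6-dihydroxycyclohex-2-ene-1,4-diyl dibenzoate | O[C@H]1[C@H](OC(=O)c2ccccc2)C=C[C@@H](OC(=O)c2ccccc2)[C@@H]1O | intermediate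
13 | (1R,4R,5R,6S)-5-(tert-butyldimethylsilyloxy)-6-hydroxycyclohex-2-ene-1,4-diyl dibenzoate | O[C@H]1[C@H](OC(=O)c2ccccc2)C=C[C@@H](OC(=O)c2ccccc2)[C@@H]1O[Si](C)(C)C(C)(C)C | intermediate
14 | (1R,4R,5S)-5-(tert-butyldimethylsilyloxy)-6-oxocyclohex-2-ene-1,4-diyl dibenzoate | O=C1[C@H](OC(=O)c2ccccc2)C=C[C@@H](OC(=O)c2ccccc2)[C@@H]1O[Si](C)(C)C(C)(C)C | intermediate
15 | (1R,4R,5R)-5-(tert-butyldimethylsilyloxy)-6-methylidenecyclohex-2-ene-1,4-diyl dibenzoate | C=C1[C@H](OC(=O)c2ccccc2)C=C[C@@H](OC(=O)c2ccccc2)[C@@H]1O[Si](C)(C)C(C)(C)C | intermediate
16 | (1R,4R,5R)-5-hydroxy-6-methylidenecyclohex-2-ene-1,4-diyl dibenzoate | C=C1[C@H](OC(=O)c2ccccc2)C=C[C@@H](OC(=O)c2ccccc2)[C@@H]1O | intermediate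
17 | (3S,4R,7R,8S)-8-hydroxy-1-oxaspiro[2.5]oct-5-ene-4,7-diyl dibenzoate | C2O[C@@]21[C@H](OC(=O)c3ccccc3)C=C[C@@H](OC(=O)c3ccccc3)[C@@H]1O | intermediate
18 | [(1S,2R,5R,6S)-2,5-bis(benzoyloxy)-1,6-dihydroxycyclohex-3-en-1-yl]methyl benzoate (CNP0128482.1) | O=C(OC[C@@]1(O)[C@H](OC(=O)c2ccccc2)C=C[C@@H](OC(=O)c2ccccc2)[C@@H]1O)c1ccccc1 | target

## Step count and least certain steps

Total step count: 13. Longest linear sequence: 13 steps (1 to 18); 7 and 9 are purchased.

**Step 6 (key step).** The most likely failure is incomplete convergence: the slower-ionising enantiomer of 8 reacts too slowly, or its carbonates hydrolyse in the aqueous base, so that the reaction behaves as a kinetic resolution. A second failure mode is attack at the other allyl terminus in the second round, which diverts material to the 1,2-dibenzoate regioisomer. The cause in both cases is that matched and mismatched ionisation rates and terminus preference are set by a ligand pocket that this crowded, tetra-oxygenated ring fills almost completely.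
Fallback, from 5 back to 12: the racemic tetraacetate 5 is subjected to the same catalyst with benzoate (from 9 and NaOH, biphasic, phase-transfer salt). Acetates ionise only in the matched enantiomer, so this kinetic resolution converts at most half of the material, with net retention at both allylic carbons, into the (1R,4R,5S,6S)-5,6-diacetoxycyclohex-2-ene-1,4-diyl dibenzoate F1 and leaves the other enantiomer of 5. Acid-catalysed methanolysis of F1 (HCl generated from acetyl chloride in MeOH, 0 °C to rt) cleaves the two acetates faster than the benzoates and gives 12.

**Step 10 (with the ketone from step 9).** The most likely failure is enolisation of 14 followed by loss of the C5 benzoate and aromatisation, before or during methylenation. A further risk is Lewis-acid-induced allylic transposition of the now doubly allylic C2 benzoate in 15. Both follow from the β-acyloxy ketone and the acidity of the allylic α-hydrogen.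
Fallback, from 14 back to 16: Peterson olefination. Me3SiCH2MgCl with CeCl3 in THF at −78 °C is a weakly basic organocerium reagent that adds to ketones faster than to esters. Addition from the face opposite the C2 and C6 oxygens, with a cold acidic quench, gives the C1 (trimethylsilyl)methyl carbinol F2. HF·pyridine then causes acid-promoted Peterson elimination and cleaves the silyl ether in the same operation, giving 16.

**Step 12.** The most likely failures are poor facial selectivity, because the hydroxyl face also carries the C2 benzoate, and oxidation of the allylic alcohol to an enone by the vanadium peroxide when epoxidation is slow.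
Fallback, from 16 to 18: hydroxyl-directed dihydroxylation with OsO4 and TMEDA in CH2Cl2 at −78 °C delivers both oxygens to the exocyclic alkene on the face of the hydrogen-bonded C6 hydroxyl. Cleavage of the osmate ester with HCl in MeOH gives the (1R,4R,5S,6S)-5,6-dihydroxy-6-(hydroxymethyl)cyclohex-2-ene-1,4-diyl dibenzoate F3. Its primary C7 hydroxyl is benzoylated selectively with benzoyl chloride and 2,4,6-collidine in CH2Cl2 at −40 °C to give 18.

**Step 13.** The most likely failure is acyl migration on the titanium-bound C6 alkoxide (C5 benzoate to C6 oxygen) or ester exchange with isopropoxide. A lesser risk is opening at C1.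
Fallback, from 17 to 18: C–O bond formation is separated from the Lewis acid. MgBr2·OEt2 in Et2O at 0 °C opens the epoxide quickly at the primary carbon and gives the C7 bromide F4, 6-(bromomethyl)-5,6-dihydroxycyclohex-2-ene-1,4-diyl dibenzoate with the configuration of 18. Silver benzoate (AgO2CPh) in toluene at 60 °C then replaces bromide by benzoate under neutral, silver-assisted conditions and gives 18.

## Further compounds

F1 | step 6 | (1R,4R,5S,6S)-5,6-diacetoxycyclohex-2-ene-1,4-diyl dibenzoate | CC(=O)O[C@H]1[C@H](OC(=O)c2ccccc2)C=C[C@@H](OC(=O)c2ccccc2)[C@@H]1OC(C)=O
F2 | step 10 | C1 (trimethylsilyl)methyl carbinol of 14 (CH2SiMe3 trans to the C2 and C6 oxygens) | C[Si](C)(C)C[C@@]1(O)[C@H](OC(=O)c2ccccc2)C=C[C@@H](OC(=O)c2ccccc2)[C@@H]1O[Si](C)(C)C(C)(C)C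
F3 | step 12 | (1R,4R,5S,6S)-5,6-dihydroxy-6-(hydroxymethyl)cyclohex-2-ene-1,4-diyl dibenzoate | OC[C@@]1(O)[C@H](OC(=O)c2ccccc2)C=C[C@@H](OC(=O)c2ccccc2)[C@@H]1O
F4 | step 13 | 6-(bromomethyl)-5,6-dihydroxycyclohex-2-ene-1,4-diyl dibenzoate (configuration of 18) | BrC[C@@]1(O)[C@H](OC(=O)c2ccccc2)C=C[C@@H](OC(=O)c2ccccc2)[C@@H]1O
A1 | alternative 1 | (1S,2R)-1,2-dihydroxycyclohexa-3,5-diene-1-carboxylic acid | OC(=O)[C@@]1(O)[C@H](O)C=CC=C1
A2 | alternative 2 | 4-(benzoyloxymethyl)-4-hydroxycyclohexa-2,5-dien-1-one | O=C1C=CC(O)(COC(=O)c2ccccc2)C=C1
A3 | alternative 2 | cis-fused C1,C6-phenylboronate of the 5,6-dihydro enone | O=C(OC[C@@]1(OB(c3ccccc3)O4)C=CC(=O)C[C@@H]14)c1ccccc1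
A4 | alternative 2 | phenylboronic acid | OB(O)c1ccccc1
A5 | alternative 3 | cyclohexene carboxylic acid with C1,C6-acetonide and C2,C5 tert-butyldimethylsilyl ethers | OC(=O)[C@@]1(OC(C)(C)O3)[C@H](O[Si](C)(C)C(C)(C)C)C=C[C@@H](O[Si](C)(C)C(C)(C)C)[C@@H]13
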